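**Retrosynthetic overview**

- Feature used: ring A carries, going round, OMe, H, CO2H, the diaryl ether oxygen, OH and Cl, and its carbons are named here by what they bear: C(OMe), C(H), C(CO2H), C(OAr), C(OH), C(Cl). C(OH) and C(OMe) are meta with C(Cl) between them (a 2-chlororesorcinol monomethyl ether), and C(OAr) beside C(CO2H) is a hidden beta-aryloxy acrylate. Ring B (ether O, H, CH3, H, OH, CO2H going round) stays intact.
- Key disconnection: ring A to diazoketone 6 plus (methoxyethynyl)trimethylsilane 11 by a photo-Wolff/vinylketene benzannulation. It makes the ring bonds C(H)–C(CO2Me), C(OH)–C(Si), C(OMe)–C(H) and C(OAr)–C(OH), with silicon holding the place of chlorine.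
- After the ring: C–Si to C–Cl by ipso-chlorodesilylation, removal of both benzyl groups, saponification of the ring A methyl ester.
- Before the ring: 6 from methyl ketone 4 by diazo transfer; 4 from ring B phenol 2 plus methyl 2-(methoxymethylene)acetoacetate 3, so the ether C–O bond is made as an aryl vinyl ether before ring A exists; 11 from acetal 7 and chlorosilane 8.
- Ring order: ring B is bought intact as acid 1; ring A is the only ring formed, in step 5.

Key step: step 5

Remark (assumption): the aryloxymethylene double bond of 4, 5 and 6 is a push–pull alkene. These compounds are drawn and named as E isomers, but a mixture of geometric isomers is acceptable because both converge on the same ring A.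

**Route**

Step 1
Reactants: 1 2,6-dihydroxy-4-methylbenzoic acid
Product: 2 benzyl 2-(benzyloxy)-6-hydroxy-4-methylbenzoate
Conditions: BnBr (2.1 equiv), K2CO3, DMF, rt
Reagents that add atoms: benzyl bromide, BrCc1ccccc1
Why: Williamson-type O-alkylation in which the carboxylate and one phenoxide are benzylated while the second phenol, hydrogen-bonded to the new ester carbonyl, is much less reactive, so the reaction should stop at the monoether; the two phenols of 1 are equivalent by symmetry.

Step 2
Reactants: 2 benzyl 2-(benzyloxy)-6-hydroxy-4-methylbenzoate; 3 methyl 2-(methoxymethylene)acetoacetate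
Product: 4 benzyl 2-(benzyloxy)-6-{[(1E)-2-(methoxycarbonyl)-3-oxobut-1-en-1-yl]oxy}-4-methylbenzoate
Conditions: 3 (3 equiv), Cs2CO3 (0.1 equiv), 4 Å MS, toluene, 90 °C, MeOH removed
Reagents that add atoms: none
Why: Addition–elimination at the beta carbon of a doubly activated vinylogous ester (vinylogous transesterification, the reaction type used to make aryloxymethylene malonates), in which the phenoxide of 2 adds to 3, methoxide leaves and is protonated by further 2, and removal of methanol with excess 3 should pull the otherwise unfavourable equilibrium towards 4.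

Step 3
Reactants: 4 benzyl 2-(benzyloxy)-6-{[(1E)-2-(methoxycarbonyl)-3-oxobut-1-en-1-yl]oxy}-4-methylbenzoate
Product: 6 benzyl 2-(benzyloxy)-6-{[(1E)-4-diazo-2-(methoxycarbonyl)-3-oxobut-1-en-1-yl]oxy}-4-methylbenzoate, via trifluoroacetyl diketone 5 (not isolated)
Conditions: LiN(SiMe3)2, THF, −78 °C; CF3CO2CH2CF3; aq. HCl work-up; then MsN3, Et3N, H2O (1 equiv), MeCN, rt
Reagents that add atoms: methanesulfonyl azide, CS(=O)(=O)N=[N+]=[N-]; 2,2,2-trifluoroethyl trifluoroacetate, O=C(OCC(F)(F)F)C(F)(F)F
Why: Detrifluoroacetylative diazo transfer (Danheiser protocol, a Regitz-type transfer): the acetyl CH3 is the only enolisable position, the hindered amide base should deprotonate it at −78 °C faster than it adds to the aryloxymethylene carbon, C-trifluoroacetylation gives the activated diketone 5, and MsN3 then delivers the two diazo nitrogens while the trifluoroacetyl group (present only in 5) is lost as the acyl sulfonamide.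

Step 4
Reactants: 7 chloroacetaldehyde dimethyl acetal; 8 chlorotrimethylsilane
Product: 11 (methoxyethynyl)trimethylsilane, via 1-chloro-2-methoxyethene 9 (not isolated), via lithium methoxyacetylide 10 (not isolated)
Conditions: n-BuLi, Et2NH, THF, 0 °C (LiNEt2, 3.1 equiv); 7, 0 °C to rt; then 8, −78 °C to rt; H2O wash, distillation
Reagents that add atoms: none
Why: Known alkoxyacetylide synthesis from an alpha-chloro acetal, in which three equivalents of amide base eliminate methanol and then HCl and deprotonate the resulting methoxyacetylene, and the acetylide is silylated on carbon by 8; the methyl ynol ether, unlike an ethyl one, cannot lose an alkene by retro-ene reaction when heated in step 5.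

Step 5
Reactants: 6 benzyl 2-(benzyloxy)-6-{[(1E)-4-diazo-2-(methoxycarbonyl)-3-oxobut-1-en-1-yl]oxy}-4-methylbenzoate; 11 (methoxyethynyl)trimethylsilane
Product: 16 benzyl 2-(benzyloxy)-6-[2-hydroxy-4-methoxy-6-(methoxycarbonyl)-3-(trimethylsilyl)phenoxy]-4-methylbenzoate, via vinylketene 12 (not isolated), via 4-vinylcyclobutenone 13 (not isolated), via silyl dienylketene 14 (not isolated), via cyclohexa-2,4-dienone 15 (not isolated)
Conditions: 11 (3 equiv), hν (300–350 nm, Pyrex), toluene, rt; then 110 °C
Reagents that add atoms: none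
Why: Photolysis of 6 expels dinitrogen and the alkenyl carbon C(CO2Me) shifts to the former diazo carbon C(H) (photochemical Wolff rearrangement) to give vinylketene 12, across whose ketene C=C the ynol ether 11 adds in a [2+2] cycloaddition to give cyclobutenone 13, forming the C(OH)–C(Si) and C(OMe)–C(H) bonds. On heating, 13 opens by 4π conrotation to the silyl-substituted dienylketene 14, which closes ring A by a thermal 6π disrotatory electrocyclisation between the ketene carbon, the future C(OH), and the aryloxy-bearing carbon C(OAr), and dienone 15 tautomerises to the phenol. The closest known reaction is the diazoketone (second-generation) Danheiser benzannulation with alkoxy- and siloxyalkynes. No stereocentre survives: the sp3 carbons of 13 and 15 are transient and racemic, and the alkene geometry disappears on aromatisation. The selectivity required is the orientation of the [2+2]; lone-pair donation from the methoxy oxygen and beta-silicon stabilisation of positive charge at the methoxy-bearing alkyne carbon make the silyl-bearing carbon the nucleophile towards the ketene carbonyl carbon, so silicon lands on the future C(Cl) and methoxy on C(OMe). Light above 300 nm is chosen so that the benzyl aryl ether and benzoate chromophores are not excited.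

Step 6
Reactants: 16 benzyl 2-(benzyloxy)-6-[2-hydroxy-4-methoxy-6-(methoxycarbonyl)-3-(trimethylsilyl)phenoxy]-4-methylbenzoate
Product: 17 benzyl 2-(benzyloxy)-6-[3-chloro-2-hydroxy-4-methoxy-6-(methoxycarbonyl)phenoxy]-4-methylbenzoate
Conditions: NCS (1.05 equiv), MeCN, 0 °C to rt
Reagents that add atoms: N-chlorosuccinimide, O=C1CCC(=O)N1Cl
Why: Electrophilic ipso-halodesilylation: the silicon-bearing carbon is ortho to both the hydroxyl and the methoxy group, and attack of Cl+ there gives an arenium ion stabilised by the beta-silicon that collapses by loss of the silyl group, which should outpace substitution of the one ring A hydrogen (para to the hydroxyl but wedged between the methoxy and ester groups) or of the ring B diether.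

Step 7
Reactants: 17 benzyl 2-(benzyloxy)-6-[3-chloro-2-hydroxy-4-methoxy-6-(methoxycarbonyl)phenoxy]-4-methylbenzoate
Product: 18 2-[3-chloro-2-hydroxy-4-methoxy-6-(methoxycarbonyl)phenoxy]-6-hydroxy-4-methylbenzoic acid
Conditions: BCl3, C6HMe5, CH2Cl2, −78 to 0 °C; aq. work-up
Reagents that add atoms: none
Why: Lewis acid dealkylation with BCl3 and pentamethylbenzene as benzyl cation scavenger: the benzyl ether ortho to the ester and the benzyl ester are cleaved through boron chelates, while the unchelated ring A methyl ether, the methyl ester and the aryl chloride should be untouched (hydrogenolysis is avoided because it would endanger the C–Cl bond).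

Step 8
Reactants: 18 2-[3-chloro-2-hydroxy-4-methoxy-6-(methoxycarbonyl)phenoxy]-6-hydroxy-4-methylbenzoic acid
Product: 19 2-(2-carboxy-3-hydroxy-5-methylphenoxy)-4-chloro-3-hydroxy-5-methoxybenzoic acid (target)
Conditions: LiOH, THF/H2O, 40 °C; then 1 M HCl, 0 °C
Reagents that add atoms: lithium hydroxide, [Li+].[OH-]
Why: Saponification (base-mediated acyl substitution) of the only remaining ester; the diaryl ether, aryl chloride and methyl ether are inert to hydroxide, and cold acidification avoids decarboxylation of the 2,6-dioxygenated benzoic acid of ring B.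

**Compound list**

1 | 2,6-dihydroxy-4-methylbenzoic acid | Cc1cc(O)c(C(=O)O)c(O)c1 | starting material
2 | benzyl 2-(benzyloxy)-6-hydroxy-4-methylbenzoate | Cc1cc(O)c(C(=O)OCc2ccccc2)c(OCc2ccccc2)c1 | intermediate
3 | methyl 2-(methoxymethylene)acetoacetate (methyl 2-(methoxymethylene)-3-oxobutanoate, geometric mixture as supplied) | COC=C(C(C)=O)C(=O)OC | starting material
4 | benzyl 2-(benzyloxy)-6-{[(1E)-2-(methoxycarbonyl)-3-oxobut-1-en-1-yl]oxy}-4-methylbenzoate | O=C(OCc1ccccc1)c1c(OCc2ccccc2)cc(C)cc1O/C=C(/C(=O)OC)C(C)=O | intermediate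
5 | benzyl 2-(benzyloxy)-6-{[(1E)-6,6,6-trifluoro-2-(methoxycarbonyl)-3,5-dioxohex-1-en-1-yl]oxy}-4-methylbenzoate | O=C(OCc1ccccc1)c1c(OCc2ccccc2)cc(C)cc1O/C=C(/C(=O)OC)C(=O)CC(=O)C(F)(F)F | intermediate (not isolated)
6 | benzyl 2-(benzyloxy)-6-{[(1E)-4-diazo-2-(methoxycarbonyl)-3-oxobut-1-en-1-yl]oxy}-4-methylbenzoate | O=C(OCc1ccccc1)c1c(OCc2ccccc2)cc(C)cc1O/C=C(/C(=O)OC)C(=O)C=[N+]=[N-] | intermediate
7 | chloroacetaldehyde dimethyl acetal (2-chloro-1,1-dimethoxyethane) | COC(CCl)OC | starting material
8 | chlorotrimethylsilane | C[Si](C)(C)Cl | starting material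
9 | 1-chloro-2-methoxyethene (transient, geometry not controlled) | COC=CCl | intermediate (not isolated)
10 | lithium methoxyacetylide | [Li]C#COC | intermediate (not isolated)
11 | (methoxyethynyl)trimethylsilane | COC#C[Si](C)(C)C | intermediate
12 | benzyl 2-(benzyloxy)-6-{[(1E)-2-(methoxycarbonyl)-4-oxobuta-1,3-dien-1-yl]oxy}-4-methylbenzoate (vinylketene) | O=C(OCc1ccccc1)c1c(OCc2ccccc2)cc(C)cc1O/C=C(/C(=O)OC)C=C=O | intermediate (not isolated)
13 | benzyl 2-(benzyloxy)-6-{[(E)-2-(methoxycarbonyl)-2-[2-methoxy-4-oxo-3-(trimethylsilyl)cyclobut-2-en-1-yl]ethenyl]oxy}-4-methylbenzoate (racemic at the ring CH) | O=C(OCc1ccccc1)c1c(OCc2ccccc2)cc(C)cc1O/C=C(/C(=O)OC)C1C(=O)C([Si](C)(C)C)=C1OC | intermediate (not isolated)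
14 | benzyl 2-(benzyloxy)-6-{[(1E,3E)-4-methoxy-2-(methoxycarbonyl)-6-oxo-5-(trimethylsilyl)hexa-1,3,5-trien-1-yl]oxy}-4-methylbenzoate (dienylketene) | O=C(OCc1ccccc1)c1c(OCc2ccccc2)cc(C)cc1O/C=C(/C(=O)OC)\C=C(\OC)C([Si](C)(C)C)=C=O | intermediate (not isolated)
15 | benzyl 2-(benzyloxy)-6-{[4-methoxy-6-(methoxycarbonyl)-2-oxo-3-(trimethylsilyl)cyclohexa-3,5-dien-1-yl]oxy}-4-methylbenzoate (racemic) | O=C(OCc1ccccc1)c1c(OCc2ccccc2)cc(C)cc1OC1C(=O)C([Si](C)(C)C)=C(OC)C=C1C(=O)OC | intermediate (not isolated)
16 | benzyl 2-(benzyloxy)-6-[2-hydroxy-4-methoxy-6-(methoxycarbonyl)-3-(trimethylsilyl)phenoxy]-4-methylbenzoate | COc1cc(C(=O)OC)c(Oc2cc(C)cc(OCc3ccccc3)c2C(=O)OCc2ccccc2)c(O)c1[Si](C)(C)C | intermediate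
17 | benzyl 2-(benzyloxy)-6-[3-chloro-2-hydroxy-4-methoxy-6-(methoxycarbonyl)phenoxy]-4-methylbenzoate | COc1cc(C(=O)OC)c(Oc2cc(C)cc(OCc3ccccc3)c2C(=O)OCc2ccccc2)c(O)c1Cl | intermediate
18 | 2-[3-chloro-2-hydroxy-4-methoxy-6-(methoxycarbonyl)phenoxy]-6-hydroxy-4-methylbenzoic acid | COc1cc(C(=O)OC)c(Oc2cc(C)cc(O)c2C(=O)O)c(O)c1Cl | intermediate
19 | 2-(2-carboxy-3-hydroxy-5-methylphenoxy)-4-chloro-3-hydroxy-5-methoxybenzoic acid | COc1cc(C(=O)O)c(Oc2cc(C)cc(O)c2C(=O)O)c(O)c1Cl | target

**Step count**

Total steps: 8. Longest linear sequence: 7 steps (1 to 2 to 4 to 6 to 16 to 17 to 18 to 19, steps 1, 2, 3, 5, 6, 7, 8); step 4 is a one-step side branch.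

**Steps most likely to fail**

Step 5. The hindered C-silyl ynol ether may add too slowly, so that the vinylketene is lost to dimerisation or to capture by phenolic product. The silicon-stabilised dienylketene may also close slowly, particularly from the geometric isomer with the aryloxy group turned inward, and the aryl ether chromophores may be cleaved photochemically. The fallback sets out from 6 and from acetylide 10 (made from 7 as in step 4) and comes back to the route at 17, bypassing step 6. Acetylide 10 would be quenched with water instead of 8, and the volatile methoxyacetylene F1 distilled into the photolysis solvent. Irradiation of 6 with methoxyacetylene F1 and warming is the parent benzannulation with a terminal alkoxyacetylene, whose unsubstituted carbon bonds to the ketene carbonyl carbon. It should pass through the silicon-free cyclobutenone F2, the dienylketene F3 and the cyclohexadienone F4 to the silicon-free phenol F5. Chlorine would then be placed by amine-catalysed ortho-selective chlorination of the phenol (SO2Cl2, catalytic 2,2,6,6-tetramethylpiperidine, toluene). The carbon between the hydroxyl and methoxy groups is the only free position ortho to the hydroxyl, so this should give 17.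

Step 3. Amide base, water or triethylamine may add to the aryloxymethylene carbon and expel the ring B phenoxide, and the enolate may condense with a second molecule of 4. The fallback sets out from 3 (with 2) and comes back to the route at 6; the diazo group is installed before the ring B phenol is attached. Compound 3 would be enolised (LiN(SiMe3)2, THF, −78 °C) and trifluoroacetylated to methyl 6,6,6-trifluoro-2-(methoxymethylene)-3,5-dioxohexanoate F6. MsN3/Et3N would convert it to methyl 4-diazo-2-(methoxymethylene)-3-oxobutanoate F7. Base-catalysed exchange of phenol 2 onto diazoketone F7 (catalytic Cs2CO3, toluene, 45 °C, reduced pressure to strip methanol) would then give 6, so the labile aryloxymethylene unit never meets amide base or aqueous amine.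

Step 2. The exchange may stall because the equilibrium favours the methyl vinylogous ester and the hydrogen-bonded, hindered phenol is a weak nucleophile, and C-alkylation of ring B may compete. The fallback sets out from 3 (with 2) and comes back to the route at 4; the leaving group is made irreversible. Compound 3 would be hydrolysed (1 M NaOH, 1 equiv, 0 °C, then cold acidification) to methyl 2-(hydroxymethylene)-3-oxobutanoate F8. O-sulfonylation (TsCl, Et3N, CH2Cl2, 0 °C) would give the enol tosylate methyl 3-oxo-2-({[(4-methylphenyl)sulfonyl]oxy}methylene)butanoate F9. Phenol 2 with K2CO3 in MeCN (0 °C to rt) would then displace tosylate by addition–elimination to give 4.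

**Further compounds**

F1 | step 5 | methoxyacetylene (methoxyethyne) | COC#C
F2 | step 5 | benzyl 2-(benzyloxy)-6-{[(E)-2-(methoxycarbonyl)-2-(2-methoxy-4-oxocyclobut-2-en-1-yl)ethenyl]oxy}-4-methylbenzoate (racemic) | O=C(OCc1ccccc1)c1c(OCc2ccccc2)cc(C)cc1O/C=C(/C(=O)OC)C1C(=O)C=C1OC
F3 | step 5 | benzyl 2-(benzyloxy)-6-{[(1E,3E)-4-methoxy-2-(methoxycarbonyl)-6-oxohexa-1,3,5-trien-1-yl]oxy}-4-methylbenzoate | O=C(OCc1ccccc1)c1c(OCc2ccccc2)cc(C)cc1O/C=C(/C(=O)OC)\C=C(\OC)C=C=O
F4 | step 5 | benzyl 2-(benzyloxy)-6-{[4-methoxy-6-(methoxycarbonyl)-2-oxocyclohexa-3,5-dien-1-yl]oxy}-4-methylbenzoate (racemic) | O=C(OCc1ccccc1)c1c(OCc2ccccc2)cc(C)cc1OC1C(=O)C=C(OC)C=C1C(=O)OC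
F5 | step 5 | benzyl 2-(benzyloxy)-6-[2-hydroxy-4-methoxy-6-(methoxycarbonyl)phenoxy]-4-methylbenzoate | COc1cc(C(=O)OC)c(Oc2cc(C)cc(OCc3ccccc3)c2C(=O)OCc2ccccc2)c(O)c1
F6 | step 3 | methyl 6,6,6-trifluoro-2-(methoxymethylene)-3,5-dioxohexanoate | COC=C(C(=O)OC)C(=O)CC(=O)C(F)(F)F
F7 | step 3 | methyl 4-diazo-2-(methoxymethylene)-3-oxobutanoate | COC=C(C(=O)OC)C(=O)C=[N+]=[N-]
F8 | step 2 | methyl 2-(hydroxymethylene)-3-oxobutanoate | CC(=O)C(=CO)C(=O)OC
F9 | step 2 | methyl 3-oxo-2-({[(4-methylphenyl)sulfonyl]oxy}methylene)butanoate | CC(=O)C(=COS(=O)(=O)c1ccc(C)cc1)C(=O)OC
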